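**Plan**
1. Cut 1 is in ring C, the 2,3-dihydropyran-4-one (numbered O1, C2(Me), C3, C4(=O), C5, C6). C3–C4 and O1–C2 are cut together in a retro oxa-[4+2]. The O1–C6=C5–C4(=O) vinylogous-ester half of ring C is the imprint of an acylketene O=C–CH=C=O standing on coumarin C3, and C2–C3 is a propene unit.
2. Helpers: the acylketene is stored as a 2,2-dimethyl-1,3-dioxin-4-one, a temporary ring that leaves as acetone. Propene is used as its (E)-1-boronate with tetracoordinate boron on C3, which activates, directs and carries the chiral auxiliary; boron is removed by hydrolysis and protodeboronation.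
3. Cut 2 is in ring B, the lactone ring: C3=C4 and O1–C2 of the coumarin, by Knoevenagel condensation–lactonisation of a salicylaldehyde with a dioxinonyl acetate.
4. Cut 3 is the aryl–C bond of the side chain: aryl Grignard plus (2R,3R)-2,3-dimethyloxirane. The CH3 and CHO groups of ring A come from two formylations.
5. Forward order: ring A is dressed, ring B is closed, ring C is closed last, then boron and two benzyl groups are taken off.
6. Stereochemistry: both side-chain centres come from the chiral-pool epoxide (inversion at the attacked carbon, retention at the carbinol carbon). C2 of ring C comes from the pinene-derived auxiliary on boron in the cycloaddition.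

Key step: step 13

Assumption: epoxide 6, amine 18 and boronic acid 21 are bought as single stereoisomers.

Step 1
Reactants: 1 5-bromobenzene-1,3-diol
Product: 2 1,3-bis(benzyloxy)-5-bromobenzene
Conditions: BnBr, K2CO3, DMF, 60 °C
Reagents that add atoms: benzyl bromide, BrCc1ccccc1
Why: Williamson ether synthesis on both phenols; benzyl ethers survive the Grignard, Vilsmeier–Haack and thermolysis steps and can be removed at the end without base.

Step 2
Reactants: 2 1,3-bis(benzyloxy)-5-bromobenzene
Product: 4 2,4-bis(benzyloxy)-6-bromobenzaldehyde, via iminium chloride 3 (not isolated)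
Conditions: POCl3, DMF, 0 → 70 °C; then H2O
Reagents that add atoms: N,N-dimethylformamide, CN(C)C=O; water, O
Why: Vilsmeier–Haack formylation should go para to one benzyloxy group and ortho to the other, next to bromine, because the position between the two benzyloxy groups is the more crowded one.

Step 3
Reactants: 4 2,4-bis(benzyloxy)-6-bromobenzaldehyde
Product: 5 1,5-bis(benzyloxy)-3-bromo-2-methylbenzene
Conditions: Et3SiH, CF3CO2H, CH2Cl2, 0 °C → rt
Reagents that add atoms: none
Why: Ionic hydrogenation, in which the doubly alkoxy-stabilised benzylic cation is reduced by the silane, turns CHO into the ring A methyl group and leaves C–Br and the benzyl ethers alone.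

Step 4
Reactants: 5 1,5-bis(benzyloxy)-3-bromo-2-methylbenzene; 6 (2R,3R)-2,3-dimethyloxirane
Product: 8 (2R,3R)-3-[3,5-bis(benzyloxy)-2-methylphenyl]butan-2-ol, via arylmagnesium bromide 7 (not isolated)
Conditions: Mg, THF, 50 °C; then CuI (10 mol %), 6, THF, −30 → 0 °C; then H2O
Reagents that add atoms: none
Why: Copper-catalysed Grignard opening of an epoxide is an SN2 process, so inversion at the attacked carbon and retention at the carbinol carbon of the C2-symmetric (R,R)-epoxide should give the (2R,3R) alcohol, both centres coming from the chiral pool.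

Step 5
Reactants: 8 (2R,3R)-3-[3,5-bis(benzyloxy)-2-methylphenyl]butan-2-ol
Product: 9 1,5-bis(benzyloxy)-3-[(2R,3R)-3-(benzyloxy)butan-2-yl]-2-methylbenzene
Conditions: NaH, BnBr, Bu4NI (cat.), THF/DMF, 0 °C → rt
Reagents that add atoms: benzyl bromide, BrCc1ccccc1
Why: Williamson ether synthesis at oxygen does not touch either stereocentre, and it masks the alcohol against lactol formation with the later aldehyde and against trapping of the acylketene.

Step 6
Reactants: 9 1,5-bis(benzyloxy)-3-[(2R,3R)-3-(benzyloxy)butan-2-yl]-2-methylbenzene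
Product: 11 2,4-bis(benzyloxy)-6-[(2R,3R)-3-(benzyloxy)butan-2-yl]-5-methylbenzaldehyde, via iminium chloride 10 (not isolated)
Conditions: POCl3, DMF, 0 → 60 °C; then H2O
Reagents that add atoms: N,N-dimethylformamide, CN(C)C=O; water, O
Why: Vilsmeier–Haack formylation should take the free position that is para to one benzyloxy group and ortho to the other, as with orcinol-type diethers, rather than the site flanked by both benzyloxy groups.

Step 7
Reactants: 11 2,4-bis(benzyloxy)-6-[(2R,3R)-3-(benzyloxy)butan-2-yl]-5-methylbenzaldehyde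
Product: 12 4-(benzyloxy)-6-[(2R,3R)-3-(benzyloxy)butan-2-yl]-2-hydroxy-5-methylbenzaldehyde
Conditions: MgBr2·OEt2, toluene/Et2O, 80 °C; then H2O
Reagents that add atoms: none
Why: Chelation-controlled ether cleavage, in which magnesium binds the aldehyde oxygen and the ortho benzyloxy oxygen in a six-membered chelate, lets bromide remove only that benzyl group.

Step 8
Reactants: 13 2,2,6-trimethyl-4H-1,3-dioxin-4-one
Product: 15 methyl 2-(2,2-dimethyl-4-oxo-4H-1,3-dioxin-6-yl)acetate, via lithium dienolate 14 (not isolated)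
Conditions: LiN(SiMe3)2, THF, −78 °C; then ClCO2Me, −78 °C
Reagents that add atoms: methyl chloroformate, COC(=O)Cl
Why: γ-Selective C-acylation of the extended lithium dienolate of the dioxinone (vinylogous Claisen-type acylation) puts the future coumarin C2 carbonyl on the methyl carbon.

Step 9
Reactants: 12 4-(benzyloxy)-6-[(2R,3R)-3-(benzyloxy)butan-2-yl]-2-hydroxy-5-methylbenzaldehyde; 15 methyl 2-(2,2-dimethyl-4-oxo-4H-1,3-dioxin-6-yl)acetate
Product: 17 7-(benzyloxy)-5-[(2R,3R)-3-(benzyloxy)butan-2-yl]-3-(2,2-dimethyl-4-oxo-4H-1,3-dioxin-6-yl)-6-methyl-2H-chromen-2-one, via alkylidene ester 16 (not isolated)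
Conditions: piperidine (20 mol %), AcOH (20 mol %), toluene, 4 Å MS, 60 °C
Reagents that add atoms: none
Why: Knoevenagel condensation of the doubly activated CH2 followed by lactonisation of the ortho phenol onto the methyl ester is the classical coumarin synthesis, and 60 °C is below the temperature at which the dioxinone ring opens.

Step 10
Reactants: 18 2,6,6-trimethylbicyclo[3.1.1]heptan-3-amine (isopinocampheylamine)
Product: 19 di-tert-butyl 2,2'-[(2,6,6-trimethylbicyclo[3.1.1]heptan-3-yl)azanediyl]diacetate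
Conditions: BrCH2CO2tBu, K2CO3, MeCN, 60 °C
Reagents that add atoms: tert-butyl bromoacetate, CC(C)(C)OC(=O)CBr
Why: Double SN2 N-alkylation of the primary amine stops at the tertiary amine for steric reasons and leaves the pinane stereocentres untouched.

Step 11
Reactants: 19 di-tert-butyl 2,2'-[(2,6,6-trimethylbicyclo[3.1.1]heptan-3-yl)azanediyl]diacetate
Product: 20 2,2'-[(2,6,6-trimethylbicyclo[3.1.1]heptan-3-yl)azanediyl]diacetic acid (pinene-derived iminodiacetic acid, PIDA)
Conditions: CF3CO2H, CH2Cl2, rt
Reagents that add atoms: none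
Why: Acidolysis of tert-butyl esters (E1 loss of 2-methylpropene) frees both acids without base.

Step 12
Reactants: 20 PIDA; 21 (E)-prop-1-enylboronic acid
Product: 22 2-[(E)-prop-1-enyl]-6-(2,6,6-trimethylbicyclo[3.1.1]heptan-3-yl)-1,3,6,2-dioxazaborocane-4,8-dione
Conditions: toluene/DMSO (10:1), Dean–Stark, reflux
Reagents that add atoms: none
Why: Dehydrative complexation of a boronic acid with an iminodiacetic acid is the standard route to MIDA-type boronates with tetracoordinate boron and keeps the alkene geometry.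

Step 13
Reactants: 17 7-(benzyloxy)-5-[(2R,3R)-3-(benzyloxy)butan-2-yl]-3-(2,2-dimethyl-4-oxo-4H-1,3-dioxin-6-yl)-6-methyl-2H-chromen-2-one; 22 (E)-prop-1-enyl PIDA boronate
Product: 24 7-(benzyloxy)-5-[(2R,3R)-3-(benzyloxy)butan-2-yl]-6-methyl-3-[(2S,3S)-2-methyl-4-oxo-3-(PIDA-boryl)-3,4-dihydro-2H-pyran-6-yl]-2H-chromen-2-one, via acylketene 23 (not isolated)
Conditions: 22 (3 equiv, the enantiomer that gives (2S,3S)-24), toluene, 110 °C, slow addition of 17, N2 sweep
Reagents that add atoms: none
Why: Proposed new method: Heating opens the dioxinone ring of 17 by retro-[4+2] loss of acetone to acylketene 23, and its s-cis O=C–CH=C=O unit then adds across the alkene of 22 in one asynchronous, inverse-electron-demand oxa-[4+2] event in which the ketene carbon (future C4) bonds to the boron-bearing carbon (C3) while the acyl oxygen (future O1) bonds to the methyl-bearing carbon (C2). The closest known reaction type is the cycloaddition of dioxinone-derived acylketenes with enol ethers to 2-alkoxy-2,3-dihydropyran-4-ones; new is the dienophile class, and the case for it is that the electron-rich σ(C–B) bond of tetracoordinate boron raises the alkene HOMO and stabilises charge on the β-carbon in the way silicon does in vinylsilanes, the same effect that makes such boronates take up electrophiles at the boron-bearing carbon. Ring C is closed by the intermolecular cycloaddition itself (four atoms from 23, two from 22), so no separate ring-closing step and no exo/endo question arises. Suprafacial addition to the (E)-alkene puts methyl and boron trans, and the absolute sense is controlled by the isopinocampheyl group on nitrogen, which lies beside the B–C(sp2) bond and, in the appropriate enantiomer, should leave only the Si face of the methyl-bearing carbon open, as in the face-selective epoxidation known for this boronate class, giving (2S,3S); only C2 remains after step 14. Regioselectivity follows from the β-boron effect, and chemoselectivity against ketene dimerisation and re-addition of acetone is secured by slow addition of 17 to an excess of 22 under a nitrogen sweep, with both hydroxyl groups masked as benzyl ethers so that no O–H can trap 23. Because the boron is coordinatively saturated it cannot migrate from C3 to the C4 oxygen, which shuts the 2H-pyran/oxatriene electrocyclic path that would racemise C2 at this temperature.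

Step 14
Reactants: 24 cycloadduct
Product: 26 7-(benzyloxy)-5-[(2R,3R)-3-(benzyloxy)butan-2-yl]-6-methyl-3-[(2S)-2-methyl-4-oxo-3,4-dihydro-2H-pyran-6-yl]-2H-chromen-2-one, via boronic acid 25 (not isolated)
Conditions: NaHCO3, H2O/MeOH/THF, rt
Reagents that add atoms: none
Why: Mild aqueous base hydrolyses the iminodiacetate cage (standard release of MIDA-type boronates), and the freed α-boryl ketone, now with an empty orbital on boron, passes boron to oxygen and is protonated at C3 (protodeboronation), which leaves CH2 at C3 and does not touch the C2–O1 bond.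

Step 15
Reactants: 26 dibenzyl ether of the target
Product: 27 7-hydroxy-5-[(2R,3R)-3-hydroxybutan-2-yl]-6-methyl-3-[(2S)-2-methyl-4-oxo-3,4-dihydro-2H-pyran-6-yl]-2H-chromen-2-one (target)
Conditions: BCl3, pentamethylbenzene, CH2Cl2, −78 °C; then H2O
Reagents that add atoms: none
Why: Lewis-acid debenzylation with Friedel–Crafts capture of the benzyl cation by pentamethylbenzene is neither reductive nor basic, so the coumarin and enone double bonds and the base-labile C2 centre of ring C should survive.

**Compound list**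
1 | 5-bromobenzene-1,3-diol | Oc1cc(O)cc(Br)c1 | starting material
2 | 1,3-bis(benzyloxy)-5-bromobenzene | Brc1cc(OCc2ccccc2)cc(OCc2ccccc2)c1 | intermediate
3 | [2,4-bis(benzyloxy)-6-bromophenyl]methylidene(dimethyl)ammonium chloride | C[N+](C)=Cc1c(Br)cc(OCc2ccccc2)cc1OCc1ccccc1.[Cl-] | intermediate
4 | 2,4-bis(benzyloxy)-6-bromobenzaldehyde | O=Cc1c(Br)cc(OCc2ccccc2)cc1OCc1ccccc1 | intermediate
5 | 1,5-bis(benzyloxy)-3-bromo-2-methylbenzene | Cc1c(Br)cc(OCc2ccccc2)cc1OCc1ccccc1 | intermediate
6 | (2R,3R)-2,3-dimethyloxirane | C[C@H]1O[C@@H]1C | starting material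
7 | [3,5-bis(benzyloxy)-2-methylphenyl]magnesium bromide | Cc1c([Mg]Br)cc(OCc2ccccc2)cc1OCc1ccccc1 | intermediate
8 | (2R,3R)-3-[3,5-bis(benzyloxy)-2-methylphenyl]butan-2-ol | Cc1c(OCc2ccccc2)cc(OCc2ccccc2)cc1[C@@H](C)[C@@H](C)O | intermediate
9 | 1,5-bis(benzyloxy)-3-[(2R,3R)-3-(benzyloxy)butan-2-yl]-2-methylbenzene | Cc1c(OCc2ccccc2)cc(OCc2ccccc2)cc1[C@@H](C)[C@@H](C)OCc1ccccc1 | intermediate
10 | {2,4-bis(benzyloxy)-6-[(2R,3R)-3-(benzyloxy)butan-2-yl]-5-methylphenyl}methylidene(dimethyl)ammonium chloride | C[N+](C)=Cc1c(OCc2ccccc2)cc(OCc2ccccc2)c(C)c1[C@@H](C)[C@@H](C)OCc1ccccc1.[Cl-] | intermediate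
11 | 2,4-bis(benzyloxy)-6-[(2R,3R)-3-(benzyloxy)butan-2-yl]-5-methylbenzaldehyde | O=Cc1c(OCc2ccccc2)cc(OCc2ccccc2)c(C)c1[C@@H](C)[C@@H](C)OCc1ccccc1 | intermediate
12 | 4-(benzyloxy)-6-[(2R,3R)-3-(benzyloxy)butan-2-yl]-2-hydroxy-5-methylbenzaldehyde | O=Cc1c(O)cc(OCc2ccccc2)c(C)c1[C@@H](C)[C@@H](C)OCc1ccccc1 | intermediate
13 | 2,2,6-trimethyl-4H-1,3-dioxin-4-one | CC1=CC(=O)OC(C)(C)O1 | starting material
14 | lithium 2,2-dimethyl-6-methylidene-6H-1,3-dioxin-4-olate | C=C1C=C(O[Li])OC(C)(C)O1 | intermediate
15 | methyl 2-(2,2-dimethyl-4-oxo-4H-1,3-dioxin-6-yl)acetate | COC(=O)CC1=CC(=O)OC(C)(C)O1 | intermediate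
16 | methyl (Z)-3-{4-(benzyloxy)-6-[(2R,3R)-3-(benzyloxy)butan-2-yl]-2-hydroxy-5-methylphenyl}-2-(2,2-dimethyl-4-oxo-4H-1,3-dioxin-6-yl)prop-2-enoate | COC(=O)/C(=C\c1c(O)cc(OCc2ccccc2)c(C)c1[C@@H](C)[C@@H](C)OCc1ccccc1)C1=CC(=O)OC(C)(C)O1 | intermediate
17 | 7-(benzyloxy)-5-[(2R,3R)-3-(benzyloxy)butan-2-yl]-3-(2,2-dimethyl-4-oxo-4H-1,3-dioxin-6-yl)-6-methyl-2H-chromen-2-one | Cc1c(OCc3ccccc3)cc2oc(=O)c(C3=CC(=O)OC(C)(C)O3)cc2c1[C@@H](C)[C@@H](C)OCc1ccccc1 | intermediate
18 | 2,6,6-trimethylbicyclo[3.1.1]heptan-3-amine (isopinocampheylamine, one enantiomer; configuration of the isopinocampheyl group not encoded in the SMILES of 18–20, 22 and 24) | CC1C2CC(C2(C)C)CC1N | starting material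
19 | di-tert-butyl 2,2'-[(2,6,6-trimethylbicyclo[3.1.1]heptan-3-yl)azanediyl]diacetate | CC1C2CC(C2(C)C)CC1N(CC(=O)OC(C)(C)C)CC(=O)OC(C)(C)C | intermediate
20 | 2,2'-[(2,6,6-trimethylbicyclo[3.1.1]heptan-3-yl)azanediyl]diacetic acid (PIDA) | CC1C2CC(C2(C)C)CC1N(CC(=O)O)CC(=O)O | intermediate
21 | (E)-prop-1-enylboronic acid | C/C=C/B(O)O | starting material
22 | 2-[(E)-prop-1-enyl]-6-(2,6,6-trimethylbicyclo[3.1.1]heptan-3-yl)-1,3,6,2-dioxazaborocane-4,8-dione | C/C=C/[B-]12OC(=O)C[N+]1(CC(=O)O2)C1CC2CC(C1C)C2(C)C | intermediate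
23 | 3-{7-(benzyloxy)-5-[(2R,3R)-3-(benzyloxy)butan-2-yl]-6-methyl-2-oxo-2H-chromen-3-yl}-3-oxoprop-1-en-1-one (acylketene) | Cc1c(OCc3ccccc3)cc2oc(=O)c(C(=O)C=C=O)cc2c1[C@@H](C)[C@@H](C)OCc1ccccc1 | intermediate
24 | 7-(benzyloxy)-5-[(2R,3R)-3-(benzyloxy)butan-2-yl]-6-methyl-3-[(2S,3S)-2-methyl-4-oxo-3-(PIDA-boryl)-3,4-dihydro-2H-pyran-6-yl]-2H-chromen-2-one | Cc1c(OCc3ccccc3)cc2oc(=O)c(C3=CC(=O)[C@@H]([B-]45OC(=O)C[N+]4(CC(=O)O5)C6CC7CC(C6C)C7(C)C)[C@H](C)O3)cc2c1[C@@H](C)[C@@H](C)OCc1ccccc1 | intermediate
25 | [(2S,3S)-6-{7-(benzyloxy)-5-[(2R,3R)-3-(benzyloxy)butan-2-yl]-6-methyl-2-oxo-2H-chromen-3-yl}-2-methyl-4-oxo-3,4-dihydro-2H-pyran-3-yl]boronic acid | Cc1c(OCc3ccccc3)cc2oc(=O)c(C3=CC(=O)[C@@H](B(O)O)[C@H](C)O3)cc2c1[C@@H](C)[C@@H](C)OCc1ccccc1 | intermediate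
26 | 7-(benzyloxy)-5-[(2R,3R)-3-(benzyloxy)butan-2-yl]-6-methyl-3-[(2S)-2-methyl-4-oxo-3,4-dihydro-2H-pyran-6-yl]-2H-chromen-2-one | Cc1c(OCc3ccccc3)cc2oc(=O)c(C3=CC(=O)C[C@H](C)O3)cc2c1[C@@H](C)[C@@H](C)OCc1ccccc1 | intermediate
27 | 7-hydroxy-5-[(2R,3R)-3-hydroxybutan-2-yl]-6-methyl-3-[(2S)-2-methyl-4-oxo-3,4-dihydro-2H-pyran-6-yl]-2H-chromen-2-one | Cc1c(O)cc2oc(=O)c(C3=CC(=O)C[C@H](C)O3)cc2c1[C@@H](C)[C@@H](C)O | target

Total step count: 15. Longest linear sequence: 11 steps (1–7, 9, 13, 14, 15).

**Steps most likely to fail**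

Step 13. The boronate alkene may be too weak a nucleophile, so that dimerisation of the acylketene outruns the cycloaddition. An ene-type hydrogen transfer from the allylic methyl group may compete. Facial shielding by the auxiliary may be weak at 110 °C.

The fallback sets out from 12 and comes back at 26, and it takes C2 from the chiral pool by known chemistry. Knoevenagel condensation–lactonisation of 12 with ethyl acetoacetate (piperidine, EtOH) would give the 3-acetylcoumarin F1. Commercial methyl (S)-3-hydroxybutanoate would be silylated (TBSCl, imidazole) to the silyl ether ester F2. Saponification (LiOH) would give the acid F3, and oxalyl chloride would give the acid chloride F4. Soft enolisation of F1 (MgBr2·OEt2, iPr2NEt, CH2Cl2) and C-acylation with F4 would give the 1,3-diketone F5. Aqueous CF3CO2H would then remove the silyl group and close ring C by attack of the free (S)-hydroxyl on the coumarin-side carbonyl and loss of water. This gives 26 with the C–O bond of the stereocentre never broken.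

Step 9. Condensation at the doubly ortho-substituted aldehyde may be slow, and long heating with piperidine may bring aminolysis of the dioxinone ring.

The fallback sets out from 13 and 12 and comes back at 17, and it makes the carbon–carbon bond intramolecularly. Dienolate 14 would be carboxylated with CO2 to the dioxinonyl acetic acid F6. Steglich esterification of the phenol of 12 with F6 (dicyclohexylcarbodiimide, DMAP, CH2Cl2, 0 °C) would give the aryl ester F7. Et3N at rt would then close ring B by intramolecular Knoevenagel condensation.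

Step 15. The Lewis acid may ionise the secondary side-chain C–O bond with aryl participation, or it may open ring C at C2, with loss of configuration in either case.

The fallback sets out from 26 and comes back at 27. It replaces Lewis-acid cleavage with hydrogenolysis (H2, Pd(OH)2 on carbon, EtOAc, rt), stopped as soon as both benzyl groups are gone so that the coumarin double bond is not reduced. No new compound is made (F0).

**Further compounds**
F1 | step 13 | 3-acetyl-7-(benzyloxy)-5-[(2R,3R)-3-(benzyloxy)butan-2-yl]-6-methyl-2H-chromen-2-one | Cc1c(OCc3ccccc3)cc2oc(=O)c(C(C)=O)cc2c1[C@@H](C)[C@@H](C)OCc1ccccc1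
F2 | step 13 | methyl (3S)-3-[(tert-butyldimethylsilyl)oxy]butanoate | C[C@H](O[Si](C)(C)C(C)(C)C)CC(=O)OC
F3 | step 13 | (3S)-3-[(tert-butyldimethylsilyl)oxy]butanoic acid | C[C@H](O[Si](C)(C)C(C)(C)C)CC(=O)O
F4 | step 13 | (3S)-3-[(tert-butyldimethylsilyl)oxy]butanoyl chloride | C[C@H](O[Si](C)(C)C(C)(C)C)CC(=O)Cl
F5 | step 13 | (5S)-1-{7-(benzyloxy)-5-[(2R,3R)-3-(benzyloxy)butan-2-yl]-6-methyl-2-oxo-2H-chromen-3-yl}-5-[(tert-butyldimethylsilyl)oxy]hexane-1,3-dione | Cc1c(OCc3ccccc3)cc2oc(=O)c(C(=O)CC(=O)C[C@H](C)O[Si](C)(C)C(C)(C)C)cc2c1[C@@H](C)[C@@H](C)OCc1ccccc1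
F6 | step 9 | 2-(2,2-dimethyl-4-oxo-4H-1,3-dioxin-6-yl)acetic acid | OC(=O)CC1=CC(=O)OC(C)(C)O1
F7 | step 9 | 5-(benzyloxy)-3-[(2R,3R)-3-(benzyloxy)butan-2-yl]-2-formyl-4-methylphenyl 2-(2,2-dimethyl-4-oxo-4H-1,3-dioxin-6-yl)acetate | O=Cc1c(OC(=O)CC2=CC(=O)OC(C)(C)O2)cc(OCc2ccccc2)c(C)c1[C@@H](C)[C@@H](C)OCc1ccccc1
F0 | step 15 | none | none
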